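Everything rests on cutting ring A out of the flavan. The benzene C4a–C5(OH)–C6(H)–C7(OMe)–C8(prenyl)–C8a(O1), a phloroglucinol with three unlike oxygens, is traced back to methoxyacetylene and an enantiopure dihydropyran (ring C). The enol ether C=C of that dihydropyran is the future C4a=C8a bond. Irradiating an α-diazo ketone attached to the enol ether starts a Wolff shift, ketene–ynol ether [2+2] addition, 4π opening and 6π closure. This one operation forms C8–C8a, C5–C6, C7–C8 and C4a–C5 and places OH, OMe and prenyl without any phenol differentiation. The precursor is a (2S,4R)-2-aryl-4-silyloxy-3,4-dihydro-2H-pyran carrying a 2-diazo-5-methylhex-4-enoyl group at C6.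

Key step: step 11

Assumption: (S)-BINOL–Ti(IV) is taken to give (S)-5, by analogy with the facial preference of this catalyst in other additions to aldehydes. Both BINOL antipodes are commercial, so the ligand is exchanged if the configurational check on 5 demands it.

Locants: monocyclic compounds carry pyran locants, and ring-A atoms carry flavan locants (pyran C6 = flavan C8a, pyran C5 = flavan C4a).

Design remarks:
- (a) Both silyl groups are TIPS. They offer no Si–CH3 protons to t-BuLi, hinder the aryl ortho positions, resist hydride and amide bases, and are still removed by fluoride.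
- (b) The benzoate is removed reductively. Basic methanolysis would endanger the aryl silyl ether and expose a phenoxide able to open ring C through a quinone methide.
- (c) The ketone is activated as its trifluoroacetyl derivative, because a simple ketone enolate does not undergo clean diazo transfer.
- (d) Long-wave light is used, because 24 is an o-hydroxybenzylic ether that short-wave UV could ionise.
- (e) Counting the 1,2-shift, the key step makes four σ-bonds (C8–C8a, C5–C6, C7–C8, C4a–C5) and breaks two (C5–C8a, C5–C8).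

Step 1
Reactants: 1 4-hydroxybenzaldehyde
Product: 2 4-(triisopropylsilyloxy)benzaldehyde
Conditions: TIPSCl, imidazole, DMF, 0 °C → rt
Reagents that add atoms: chlorotriisopropylsilane (TIPSCl), CC(C)[Si](Cl)(C(C)C)C(C)C
Why: Imidazole-promoted O-silylation of a phenol masks the acidic OH, which would otherwise poison the titanium catalyst and consume the organolithium reagent used later.

Step 2
Reactants: 2 4-(triisopropylsilyloxy)benzaldehyde; 3 (E)-1-methoxy-3-(trimethylsilyloxy)buta-1,3-diene
Product: 5 (S)-2-[4-(triisopropylsilyloxy)phenyl]-2,3-dihydro-4H-pyran-4-one, via Mukaiyama aldol silyl ether 4 (not isolated)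
Conditions: (S)-BINOL (20 mol %), Ti(OiPr)4 (10 mol %), 4 Å MS, Et2O, −20 °C; then TFA, CH2Cl2, 0 °C
Reagents that add atoms: none
Why: Catalytic asymmetric hetero-Diels–Alder reaction in its Ti(IV)–BINOL form (Mukaiyama aldol addition, then acid-induced ring closure with loss of methanol), in which the chiral titanium complex shields one face of the bound aldehyde and so sets C2 as S.

Step 3
Reactants: 5 (S)-2-[4-(triisopropylsilyloxy)phenyl]-2,3-dihydro-4H-pyran-4-one
Product: 6 (2S,4S)-2-[4-(triisopropylsilyloxy)phenyl]-3,4-dihydro-2H-pyran-4-ol (2,4-cis)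
Conditions: NaBH4, CeCl3·7H2O, MeOH, −78 → −40 °C
Reagents that add atoms: none
Why: Luche 1,2-reduction, in which hydride adds axially to the half-chair that holds the aryl group equatorial, so the new C4 carbinol is pseudo-equatorial and cis to the aryl group (4S) while cerium suppresses conjugate reduction.

Step 4
Reactants: 6 (2S,4S)-2-[4-(triisopropylsilyloxy)phenyl]-3,4-dihydro-2H-pyran-4-ol
Product: 7 (2S,4R)-2-[4-(triisopropylsilyloxy)phenyl]-3,4-dihydro-2H-pyran-4-yl benzoate (2,4-trans)
Conditions: PhCO2H, PPh3, DIAD, toluene, −20 → 0 °C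
Reagents that add atoms: benzoic acid, O=C(O)c1ccccc1
Why: Mitsunobu reaction, in which SN2 displacement of the oxyphosphonium group by benzoate inverts C4 to R as in the glucal-to-allal inversion of glycal allylic alcohols, with low temperature and a non-polar solvent holding back ionisation and SN2′ attack at C6.

Step 5
Reactants: 7 (2S,4R)-2-[4-(triisopropylsilyloxy)phenyl]-3,4-dihydro-2H-pyran-4-yl benzoate
Product: 8 (2S,4R)-2-[4-(triisopropylsilyloxy)phenyl]-3,4-dihydro-2H-pyran-4-ol (2,4-trans)
Conditions: DIBAL-H (2.5 equiv), CH2Cl2, −78 °C; aq. Rochelle salt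
Reagents that add atoms: none
Why: Reductive ester cleavage breaks only the acyl–oxygen bond, so C4 keeps its configuration, and the cold non-basic medium leaves the aryl silyl ether and the enol ether alone.

Step 6
Reactants: 8 (2S,4R)-2-[4-(triisopropylsilyloxy)phenyl]-3,4-dihydro-2H-pyran-4-ol
Product: 9 (2S,4R)-4-(triisopropylsilyloxy)-2-[4-(triisopropylsilyloxy)phenyl]-3,4-dihydro-2H-pyran
Conditions: TIPSOTf, 2,6-lutidine, CH2Cl2, −78 → 0 °C
Reagents that add atoms: triisopropylsilyl triflate (TIPSOTf), CC(C)[Si](OS(=O)(=O)C(F)(F)F)(C(C)C)C(C)C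
Why: O-silylation of a secondary allylic alcohol with a silyl triflate and a hindered base leaves the C4–O bond and its configuration intact, and the excess lutidine keeps the medium free of acid so that Ferrier-type ionisation is not triggered.

Step 7
Reactants: 10 5-methylhex-4-enoic acid
Product: 12 N-methoxy-N,5-dimethylhex-4-enamide, via acyl imidazolide 11 (not isolated)
Conditions: CDI, CH2Cl2, rt; then MeNH(OMe)·HCl, rt
Reagents that add atoms: N,O-dimethylhydroxylamine hydrochloride, CNOC.Cl; 1,1'-carbonyldiimidazole, O=C(n1ccnc1)n1ccnc1 (imidazolyl group in 11 only)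
Why: Amide coupling through the acyl imidazolide gives the Weinreb amide under neutral conditions that do not touch the trisubstituted alkene.

Step 8
Reactants: 9 (2S,4R)-4-(triisopropylsilyloxy)-2-[4-(triisopropylsilyloxy)phenyl]-3,4-dihydro-2H-pyran; 12 N-methoxy-N,5-dimethylhex-4-enamide
Product: 14 5-methyl-1-[(2S,4R)-4-(triisopropylsilyloxy)-2-[4-(triisopropylsilyloxy)phenyl]-3,4-dihydro-2H-pyran-6-yl]hex-4-en-1-one, via C6-lithio dihydropyran 13 (not isolated)
Conditions: t-BuLi (1.5–2 equiv), THF, −78 → 0 °C; then 12, −78 → −20 °C; pH 7 buffer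
Reagents that add atoms: tert-butyllithium, [Li]C(C)(C)C (lithium in 13 only)
Why: Vinylic α-lithiation of a cyclic enol ether (the method used for C1 metalation of silyl-protected glycals) followed by Weinreb ketone synthesis, whose chelated adduct stops over-addition, while the para-silyloxy donor and the tertiary nature of benzylic C2–H disfavour the competing metalation so that C2 and C4 stay untouched.

Step 9
Reactants: 14 5-methyl-1-[(2S,4R)-4-(triisopropylsilyloxy)-2-[4-(triisopropylsilyloxy)phenyl]-3,4-dihydro-2H-pyran-6-yl]hex-4-en-1-one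
Product: 16 2-diazo-5-methyl-1-[(2S,4R)-4-(triisopropylsilyloxy)-2-[4-(triisopropylsilyloxy)phenyl]-3,4-dihydro-2H-pyran-6-yl]hex-4-en-1-one, via trifluoroacetyl diketone 15 (not isolated)
Conditions: LiHMDS, THF, −78 °C; CF3CO2CH2CF3; cold dilute HCl work-up; then p-ABSA, Et3N, H2O (1 equiv), MeCN, rt
Reagents that add atoms: 4-acetamidobenzenesulfonyl azide (p-ABSA), CC(=O)Nc1ccc(cc1)S(=O)(=O)N=[N+]=[N-]; 2,2,2-trifluoroethyl trifluoroacetate, O=C(OCC(F)(F)F)C(F)(F)F (CF3CO group in 15 only)
Why: Deacylative (detrifluoroacetylative) Regitz-type diazo transfer, in which the only kinetically accessible enolate (the α′-CH2) is trifluoroacetylated for activation and the sulfonyl azide then delivers N2 with loss of the trifluoroacetyl group, a sequence suited to α′-diazo enones.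

Step 10
Reactants: 17 chloroacetaldehyde dimethyl acetal
Product: 19 methoxyacetylene, via sodium methoxyacetylide 18 (not isolated)
Conditions: NaNH2 (3 equiv), liq. NH3, −33 °C; evaporate NH3; cold sat. aq. NaCl; distil into ClCH2CH2Cl at −20 °C
Reagents that add atoms: sodium amide, [Na+].[NH2-] (sodium in 18 only)
Why: Base-induced double β-elimination (methanol first, then hydrogen chloride) from the α-chloro acetal is the standard preparation of alkoxyacetylenes, and the third equivalent of amide stores the product as its acetylide until the aqueous quench.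

Step 11
Reactants: 16 2-diazo-5-methyl-1-[(2S,4R)-4-(triisopropylsilyloxy)-2-[4-(triisopropylsilyloxy)phenyl]-3,4-dihydro-2H-pyran-6-yl]hex-4-en-1-one; 19 methoxyacetylene
Product: 24 (2S,4R)-7-methoxy-8-(3-methylbut-2-enyl)-4-(triisopropylsilyloxy)-2-[4-(triisopropylsilyloxy)phenyl]chroman-5-ol, via ketene 20 (not isolated), via vinylcyclobutenone 21 (not isolated), via dienylketene 22 (not isolated), via cyclohexadienone tautomer 23 (not isolated)
Conditions: 19 (5 equiv), ClCH2CH2Cl (0.05 M, degassed, passed through basic alumina), hν (350–365 nm, Pyrex), 10 °C, dry-ice condenser; purge excess 19; then 80 °C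
Reagents that add atoms: none
Why: Direct excitation expels N2 and the sp2 carbon C8a shifts from the carbonyl carbon to the diazo carbon (photo-Wolff rearrangement, new bond C8–C8a) to give ketene 20, whose electrophilic carbonyl carbon is attacked by the nucleophilic CH terminus of the ynol ether, so that the [2+2] adduct 21 holds C5–C6 and C7–C8. Conrotatory 4π opening of 21, by light or on warming, cleaves C5–C8 to dienylketene 22, and ring A closes by a disrotatory 6π electrocyclisation that joins the ketene carbon C5 to the enol ether β-carbon C4a, after which enolisation of 23 gives the phenol. This is the Danheiser benzannulation in its photochemical diazo ketone form, established for vinyl, aryl and heteroaryl diazo ketones in combination with alkoxy- and siloxyalkynes, so only the molecule is new. No stereocentre is created, since the quaternary carbon of 21 and the C4a–H centre of 23 are erased, and C2 and C4 take part in no bond change. The regiochemistry (OH at C5, H at C6, OMe at C7, prenyl at C8) follows from the ketene/ynol ether polarity and from the prenyl group already sitting on the diazo carbon. The chemoselectivity needed is alkenyl migration over 1,2-hydride shift from the allylic CH2, which unsensitised irradiation, the absence of metals and the high migratory aptitude of the electron-rich alkenyl group favour, while light above 300 nm spares the aryl ether and the o-hydroxybenzylic silyl ether of 24.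

Step 12
Reactants: 24 (2S,4R)-7-methoxy-8-(3-methylbut-2-enyl)-4-(triisopropylsilyloxy)-2-[4-(triisopropylsilyloxy)phenyl]chroman-5-ol
Product: 25 (2S,4R)-2-(4-hydroxyphenyl)-7-methoxy-8-(3-methylbut-2-enyl)chroman-4,5-diol (4,5,4'-trihydroxy-7-methoxy-8-prenylflavan)
Conditions: TBAF/AcOH (1:1, 3 equiv), THF, 0 °C → rt; neutral work-up, Et3N-deactivated silica
Reagents that add atoms: none
Why: Fluoride-induced cleavage of both Si–O bonds, in which the acetic acid buffer keeps the 4'- and 5-phenols protonated and so blocks quinone methide pathways (opening of C2–O1, ionisation at C4), while no acid strong enough to ionise the trioxygenated benzylic C4–OH is present, so both stereocentres persist.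

Compound list
1 | 4-hydroxybenzaldehyde | O=Cc1ccc(O)cc1 | starting material
2 | 4-(triisopropylsilyloxy)benzaldehyde | O=Cc1ccc(O[Si](C(C)C)(C(C)C)C(C)C)cc1 | intermediate
3 | (E)-1-methoxy-3-(trimethylsilyloxy)buta-1,3-diene | CO/C=C/C(=C)O[Si](C)(C)C | starting material
4 | (1E,5S)-1-methoxy-5-(trimethylsilyloxy)-5-[4-(triisopropylsilyloxy)phenyl]pent-1-en-3-one | CO/C=C/C(=O)C[C@H](O[Si](C)(C)C)c1ccc(O[Si](C(C)C)(C(C)C)C(C)C)cc1 | intermediate
5 | (S)-2-[4-(triisopropylsilyloxy)phenyl]-2,3-dihydro-4H-pyran-4-one | O=C1C=CO[C@H](c2ccc(O[Si](C(C)C)(C(C)C)C(C)C)cc2)C1 | intermediate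
6 | (2S,4S)-2-[4-(triisopropylsilyloxy)phenyl]-3,4-dihydro-2H-pyran-4-ol | C1=C[C@@H](O)C[C@@H](c2ccc(O[Si](C(C)C)(C(C)C)C(C)C)cc2)O1 | intermediate
7 | (2S,4R)-2-[4-(triisopropylsilyloxy)phenyl]-3,4-dihydro-2H-pyran-4-yl benzoate | C1=C[C@H](OC(=O)c3ccccc3)C[C@@H](c2ccc(O[Si](C(C)C)(C(C)C)C(C)C)cc2)O1 | intermediate
8 | (2S,4R)-2-[4-(triisopropylsilyloxy)phenyl]-3,4-dihydro-2H-pyran-4-ol | C1=C[C@H](O)C[C@@H](c2ccc(O[Si](C(C)C)(C(C)C)C(C)C)cc2)O1 | intermediate
9 | (2S,4R)-4-(triisopropylsilyloxy)-2-[4-(triisopropylsilyloxy)phenyl]-3,4-dihydro-2H-pyran | C1=C[C@H](O[Si](C(C)C)(C(C)C)C(C)C)C[C@@H](c2ccc(O[Si](C(C)C)(C(C)C)C(C)C)cc2)O1 | intermediate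
10 | 5-methylhex-4-enoic acid | CC(C)=CCCC(=O)O | starting material
11 | 1-(imidazol-1-yl)-5-methylhex-4-en-1-one | CC(C)=CCCC(=O)n1ccnc1 | intermediate
12 | N-methoxy-N,5-dimethylhex-4-enamide | CC(C)=CCCC(=O)N(C)OC | intermediate
13 | [(2S,4R)-4-(triisopropylsilyloxy)-2-[4-(triisopropylsilyloxy)phenyl]-3,4-dihydro-2H-pyran-6-yl]lithium | [Li]C1=C[C@H](O[Si](C(C)C)(C(C)C)C(C)C)C[C@@H](c2ccc(O[Si](C(C)C)(C(C)C)C(C)C)cc2)O1 | intermediate
14 | 5-methyl-1-[(2S,4R)-4-(triisopropylsilyloxy)-2-[4-(triisopropylsilyloxy)phenyl]-3,4-dihydro-2H-pyran-6-yl]hex-4-en-1-one | CC(C)=CCCC(=O)C1=C[C@H](O[Si](C(C)C)(C(C)C)C(C)C)C[C@@H](c2ccc(O[Si](C(C)C)(C(C)C)C(C)C)cc2)O1 | intermediate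
15 | 4,4,4-trifluoro-2-(3-methylbut-2-enyl)-1-[(2S,4R)-4-(triisopropylsilyloxy)-2-[4-(triisopropylsilyloxy)phenyl]-3,4-dihydro-2H-pyran-6-yl]butane-1,3-dione (C2 epimers and enol) | CC(C)=CCC(C(=O)C(F)(F)F)C(=O)C1=C[C@H](O[Si](C(C)C)(C(C)C)C(C)C)C[C@@H](c2ccc(O[Si](C(C)C)(C(C)C)C(C)C)cc2)O1 | intermediate
16 | 2-diazo-5-methyl-1-[(2S,4R)-4-(triisopropylsilyloxy)-2-[4-(triisopropylsilyloxy)phenyl]-3,4-dihydro-2H-pyran-6-yl]hex-4-en-1-one | CC(C)=CCC(=[N+]=[N-])C(=O)C1=C[C@H](O[Si](C(C)C)(C(C)C)C(C)C)C[C@@H](c2ccc(O[Si](C(C)C)(C(C)C)C(C)C)cc2)O1 | intermediate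
17 | chloroacetaldehyde dimethyl acetal | COC(CCl)OC | starting material
18 | sodium methoxyacetylide | [Na+].[C-]#COC | intermediate
19 | methoxyacetylene | COC#C | intermediate
20 | 5-methyl-2-[(2S,4R)-4-(triisopropylsilyloxy)-2-[4-(triisopropylsilyloxy)phenyl]-3,4-dihydro-2H-pyran-6-yl]hexa-1,4-dien-1-one (ketene) | CC(C)=CCC(=C=O)C1=C[C@H](O[Si](C(C)C)(C(C)C)C(C)C)C[C@@H](c2ccc(O[Si](C(C)C)(C(C)C)C(C)C)cc2)O1 | intermediate
21 | 3-methoxy-4-(3-methylbut-2-enyl)-4-[(2S,4R)-4-(triisopropylsilyloxy)-2-[4-(triisopropylsilyloxy)phenyl]-3,4-dihydro-2H-pyran-6-yl]cyclobut-2-en-1-one (both epimers at the quaternary carbon) | COC1=CC(=O)C1(CC=C(C)C)C3=C[C@H](O[Si](C(C)C)(C(C)C)C(C)C)C[C@@H](c2ccc(O[Si](C(C)C)(C(C)C)C(C)C)cc2)O3 | intermediate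
22 | (3E)-3-methoxy-7-methyl-4-[(2S,4R)-4-(triisopropylsilyloxy)-2-[4-(triisopropylsilyloxy)phenyl]-3,4-dihydro-2H-pyran-6-yl]octa-1,3,6-trien-1-one (dienylketene) | O=C=C/C(OC)=C(/CC=C(C)C)C1=C[C@H](O[Si](C(C)C)(C(C)C)C(C)C)C[C@@H](c2ccc(O[Si](C(C)C)(C(C)C)C(C)C)cc2)O1 | intermediate
23 | (2S,4R)-7-methoxy-8-(3-methylbut-2-enyl)-4-(triisopropylsilyloxy)-2-[4-(triisopropylsilyloxy)phenyl]-2,3,4,4a-tetrahydro-5H-chromen-5-one (C4a unassigned) | COC1=CC(=O)C2C(=C1CC=C(C)C)O[C@H](c1ccc(O[Si](C(C)C)(C(C)C)C(C)C)cc1)C[C@H]2O[Si](C(C)C)(C(C)C)C(C)C | intermediate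
24 | (2S,4R)-7-methoxy-8-(3-methylbut-2-enyl)-4-(triisopropylsilyloxy)-2-[4-(triisopropylsilyloxy)phenyl]chroman-5-ol | COc1cc(O)c2c(c1CC=C(C)C)O[C@H](c1ccc(O[Si](C(C)C)(C(C)C)C(C)C)cc1)C[C@H]2O[Si](C(C)C)(C(C)C)C(C)C | intermediate
25 | (2S,4R)-2-(4-hydroxyphenyl)-7-methoxy-8-(3-methylbut-2-enyl)chroman-4,5-diol | COc1cc(O)c2c(c1CC=C(C)C)O[C@H](c1ccc(O)cc1)C[C@H]2O | target

Total step count: 12. Longest linear sequence: 10 steps (1 → 2 → 5 → 6 → 7 → 8 → 9 → 14 → 16 → 24 → 25). Steps 7 and 10 are side branches.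

Steps most likely to fail

**Step 11.** After loss of nitrogen, hydride migration from the allylic CH2 may outrun the alkenyl migration. The ketene may also be intercepted by the phenol that is being formed, and prolonged irradiation may ionise the benzylic C4–O bond of the product.

The fallback sets out from 13 and rejoins at 24. It takes the carbene-adjacent CH2 out of the photochemical step and attaches the prenyl group afterwards.
- Lithio species 13 is acylated with N-methoxy-N-methylacetamide to the methyl ketone F1.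
- F1 is trifluoroacetylated to the 1,3-diketone F2 and converted by the diazo transfer of step 9 into the diazomethyl ketone F3. This is the substitution pattern for which the benzannulation is best documented, and it has no migratable hydrogen beside the carbene centre.
- Irradiation with 19 as in step 11 should give the 8-unsubstituted phenol F4.
- NBS in CH2Cl2 at −78 °C should brominate C8 to the aryl bromide F5. C8 is para to the 5-OH and is the position attacked first in 5,7-dioxygenated flavans.
- Suzuki–Miyaura coupling with prenylboronic acid pinacol ester (Pd, bulky biarylphosphine chosen for linear selectivity, K3PO4, aqueous THF) then gives 24.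

**Step 8.** Deprotonation at the benzylic C2–H may compete with C6–H metalation and lead to loss of configuration or ring opening. Metalation may also stay incomplete, or the vinyllithium may merely enolise the amide.

The fallback sets out from 9 (and 10) and rejoins at 14. It avoids strong base altogether.
- Iridium-catalysed vinylic C–H borylation ([Ir(OMe)(cod)]2, dtbpy, B2pin2, hexane, 50 °C) should give the C6 boronate F6. This reaction is α-selective for 4-substituted dihydropyrans and blind to the hindered C–H bonds of the 1,4-disubstituted arene.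
- Acid 10 is turned into the acid chloride F7 with oxalyl chloride and catalytic DMF.
- Anhydrous acylative Suzuki–Miyaura coupling (Pd(PPh3)4, Cs2CO3, toluene) joins F6 and F7 to give 14.

**Step 4.** The activated allylic alcohol may ionise to the oxocarbenium ion, which would erode the inversion, or the carboxylate may attack at C6 in the SN2′ sense.

The fallback sets out from 6 and rejoins at 8, so that step 5 is bypassed as well. It relays the configuration by a sigmatropic shift instead of a substitution at C4.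
- Alcohol 6 is acetylated (Ac2O, pyridine) to the cis acetate F8.
- Ferrier rearrangement with thiophenol (BF3·OEt2, CH2Cl2, −78 °C) should give the 6-phenylthio-3,6-dihydro-2H-pyran F9. Its sulfur is axial through the anomeric effect and hence trans to the aryl group.
- mCPBA at −78 °C gives the sulfoxide F10.
- The suprafacial Mislow–Evans [2,3] shift of F10 passes the oxygen to C4 on the same face, forming the allylic sulfenate F11.
- Piperidine cleaves F11 to the trans alcohol 8. This is the sequence known for turning glucal-type into allal-type glycals.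

Further compounds
F1 | step 11 | 1-[(2S,4R)-4-(triisopropylsilyloxy)-2-[4-(triisopropylsilyloxy)phenyl]-3,4-dihydro-2H-pyran-6-yl]ethan-1-one | CC(=O)C1=C[C@H](O[Si](C(C)C)(C(C)C)C(C)C)C[C@@H](c2ccc(O[Si](C(C)C)(C(C)C)C(C)C)cc2)O1
F2 | step 11 | 4,4,4-trifluoro-1-[(2S,4R)-4-(triisopropylsilyloxy)-2-[4-(triisopropylsilyloxy)phenyl]-3,4-dihydro-2H-pyran-6-yl]butane-1,3-dione | O=C(CC(=O)C(F)(F)F)C1=C[C@H](O[Si](C(C)C)(C(C)C)C(C)C)C[C@@H](c2ccc(O[Si](C(C)C)(C(C)C)C(C)C)cc2)O1
F3 | step 11 | 2-diazo-1-[(2S,4R)-4-(triisopropylsilyloxy)-2-[4-(triisopropylsilyloxy)phenyl]-3,4-dihydro-2H-pyran-6-yl]ethan-1-one | [N-]=[N+]=CC(=O)C1=C[C@H](O[Si](C(C)C)(C(C)C)C(C)C)C[C@@H](c2ccc(O[Si](C(C)C)(C(C)C)C(C)C)cc2)O1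
F4 | step 11 | (2S,4R)-7-methoxy-4-(triisopropylsilyloxy)-2-[4-(triisopropylsilyloxy)phenyl]chroman-5-ol | COc1cc(O)c2c(c1)O[C@H](c1ccc(O[Si](C(C)C)(C(C)C)C(C)C)cc1)C[C@H]2O[Si](C(C)C)(C(C)C)C(C)C
F5 | step 11 | (2S,4R)-8-bromo-7-methoxy-4-(triisopropylsilyloxy)-2-[4-(triisopropylsilyloxy)phenyl]chroman-5-ol | COc1cc(O)c2c(c1Br)O[C@H](c1ccc(O[Si](C(C)C)(C(C)C)C(C)C)cc1)C[C@H]2O[Si](C(C)C)(C(C)C)C(C)C
F6 | step 8 | 2-[(2S,4R)-4-(triisopropylsilyloxy)-2-[4-(triisopropylsilyloxy)phenyl]-3,4-dihydro-2H-pyran-6-yl]-4,4,5,5-tetramethyl-1,3,2-dioxaborolane | CC1(C)OB(OC1(C)C)C2=C[C@H](O[Si](C(C)C)(C(C)C)C(C)C)C[C@@H](c3ccc(O[Si](C(C)C)(C(C)C)C(C)C)cc3)O2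
F7 | step 8 | 5-methylhex-4-enoyl chloride | CC(C)=CCCC(=O)Cl
F8 | step 4 | (2S,4S)-2-[4-(triisopropylsilyloxy)phenyl]-3,4-dihydro-2H-pyran-4-yl acetate | C1=C[C@@H](OC(C)=O)C[C@@H](c2ccc(O[Si](C(C)C)(C(C)C)C(C)C)cc2)O1
F9 | step 4 | (2S,6R)-6-(phenylsulfanyl)-2-[4-(triisopropylsilyloxy)phenyl]-3,6-dihydro-2H-pyran | C1=C[C@@H](Sc2ccccc2)O[C@H](c2ccc(O[Si](C(C)C)(C(C)C)C(C)C)cc2)C1
F10 | step 4 | (2S,6R)-6-(phenylsulfinyl)-2-[4-(triisopropylsilyloxy)phenyl]-3,6-dihydro-2H-pyran (both sulfur epimers) | C1=C[C@@H](S(=O)c2ccccc2)O[C@H](c2ccc(O[Si](C(C)C)(C(C)C)C(C)C)cc2)C1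
F11 | step 4 | (2S,4R)-2-[4-(triisopropylsilyloxy)phenyl]-3,4-dihydro-2H-pyran-4-yl benzenesulfenate | C1=C[C@H](OSc3ccccc3)C[C@@H](c2ccc(O[Si](C(C)C)(C(C)C)C(C)C)cc2)O1
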